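**Plan**
Locants: ring A = C1 butyryl, C2 OH, C3 Me, C4 OH, C5 bridge CH2, C6 OH; ring B = C1' bridge, C2' OH, C3' butyryl, C4' OH, C5' Me, C6' OMe.
Cuts, in retrosynthetic order: the C3'-acyl bond (Friedel-Crafts); C5-C6 and C1-C2 of ring A ((4+2) cycloreversion); the C5-CH2 bond (aldol); the CH2-C1' bond (formylation).
Enabling feature: ring A has oxygen on C2, C4 and C6 and an acyl group on C1. The pair C6(O)-C1(acyl) is therefore the push-pull alkyne EtO-C≡C-C(O)Pr, and C2(O)-C3(Me)-C4(O)-C5(CH2Ar) is the bis(silyl) dienol ether of a 2-methyl-3-oxo ester whose OMe leaves on aromatization.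
Forward: ring B is bought as 2-methylphloroglucinol and fitted with CHO, two benzyl groups and one methyl group. A keto ester dianion is added to the aldehyde, the carbinol is deoxygenated, and double silylation gives the diene. The cycloaddition builds ring A, the only ring made, and hydrogenolysis, C3' butyrylation and de-ethylation finish the route.
Stereochemistry: the target has no stereocentre and all transient sp3 centres are erased. Only the Z geometry of the diene C3=C4 bond matters, and kinetic deprotonation sets it.

Key step: step 10

Remark on the chemistry: the aldol adduct, the keto ester, the propargylic alcohol and the cycloadduct are handled as racemates or diastereomer mixtures and drawn without configuration. The geometry of the enol ether and ketene acetal C=C bonds next to the ester carbon is left undefined, because it has no bearing on the outcome.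

**Step 1**
Reactants: 1 2-methylphloroglucinol
Product: 3 2,4,6-trihydroxy-3-methylbenzaldehyde, via aryl iminium chloride 2 (not isolated)
Conditions: POCl3 (1.1 equiv), DMF, EtOAc, 0 °C to rt; then H2O, rt
Reagents that add atoms: N,N-dimethylformamide CN(C)C=O; water O
Why: Vilsmeier-Haack formylation of a phloroglucinol needs no protection, the two open ring carbons of 1 are equivalent by symmetry so only one monoaldehyde is possible, and iminium salt 2 is too electron-poor to be attacked a second time.

**Step 2**
Reactants: 3 2,4,6-trihydroxy-3-methylbenzaldehyde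
Product: 4 4,6-bis(benzyloxy)-2-hydroxy-3-methylbenzaldehyde
Conditions: BnBr (2.05 equiv), K2CO3 (2.2 equiv), DMF, 0 °C to rt
Reagents that add atoms: benzyl bromide BrCc1ccccc1
Why: Williamson etherification under partial-alkylation control, as known for 3-methylphloroacylphenones, should alkylate the unchelated para hydroxyl at C4 first and the less crowded ortho hydroxyl at C6 next, while the C2 hydroxyl, wedged between methyl and formyl and hydrogen-bonded to the carbonyl oxygen, is left over with two equivalents of halide.

**Step 3**
Reactants: 4 4,6-bis(benzyloxy)-2-hydroxy-3-methylbenzaldehyde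
Product: 5 4,6-bis(benzyloxy)-2-methoxy-3-methylbenzaldehyde
Conditions: MeI (3 equiv), K2CO3 (2 equiv), DMF, 40 °C
Reagents that add atoms: iodomethane CI
Why: Williamson methylation of the one remaining, chelated phenol needs only an excess of a small electrophile in a dipolar solvent, and nothing else in 4 can be alkylated.

**Step 4**
Reactants: 5 4,6-bis(benzyloxy)-2-methoxy-3-methylbenzaldehyde; 6 methyl 2-methylacetoacetate
Product: 8 methyl 5-[4,6-bis(benzyloxy)-2-methoxy-3-methylphenyl]-5-hydroxy-2-methyl-3-oxopentanoate, via dilithio dianion 7 (not isolated)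
Conditions: 6 (1.3 equiv), LiN(iPr)2 (2.7 equiv), THF, 0 °C; then 5, -78 °C; AcOH quench at -78 °C
Reagents that add atoms: none
Why: Gamma-selective aldol addition of a beta-keto ester dianion, whose terminal carbanion is by far the more nucleophilic site, forms the future C5-CH2 bond from the stable aldehyde and avoids a 2,4,6-trialkoxybenzyl halide that would alkylate itself; the carbinol and alpha-methyl stereocentres arise uncontrolled and are erased later.

**Step 5**
Reactants: 8 methyl 5-[4,6-bis(benzyloxy)-2-methoxy-3-methylphenyl]-5-hydroxy-2-methyl-3-oxopentanoate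
Product: 9 methyl 5-[4,6-bis(benzyloxy)-2-methoxy-3-methylphenyl]-2-methyl-3-oxopentanoate
Conditions: Et3SiH (6 equiv), CF3CO2H (3 equiv), CH2Cl2 (0.02 M), -40 to 0 °C
Reagents that add atoms: none
Why: In this ionic hydrogenation the hydroxyl group leaves under mild acid because three ortho/para oxygen donors stabilise the benzylic cation, excess silane at high dilution should deliver hydride before another arene can attack, and the keto ester and benzyl ethers are inert at or below 0 °C.

**Step 6**
Reactants: 9 methyl 5-[4,6-bis(benzyloxy)-2-methoxy-3-methylphenyl]-2-methyl-3-oxopentanoate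
Product: 10 methyl 5-[4,6-bis(benzyloxy)-2-methoxy-3-methylphenyl]-2-methyl-3-(trimethylsilyloxy)pent-2-enoate
Conditions: Me3SiCl (1.8 equiv), Et3N (2 equiv), PhMe, rt, 48-72 h; filtration under argon, used crude
Reagents that add atoms: chlorotrimethylsilane C[Si](C)(C)Cl
Why: Soft O-silylation of the enolisable beta-keto ester with Me3SiCl and Et3N is the standard first stage of bis(silyloxy)diene synthesis, and the enol ether geometry is irrelevant.

**Step 7**
Reactants: 10 methyl 5-[4,6-bis(benzyloxy)-2-methoxy-3-methylphenyl]-2-methyl-3-(trimethylsilyloxy)pent-2-enoate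
Product: 12 (3Z)-5-[4,6-bis(benzyloxy)-2-methoxy-3-methylphenyl]-1-methoxy-2-methyl-1,3-bis(trimethylsilyloxy)penta-1,3-diene, via lithium dienolate 11 (not isolated)
Conditions: LiN(iPr)2 (1.3 equiv), THF, -78 °C; Me3SiCl (1.5 equiv), -78 °C to rt; pentane, filtration under argon, used crude
Reagents that add atoms: chlorotrimethylsilane C[Si](C)(C)Cl
Why: Kinetic gamma-deprotonation of the beta-silyloxy enoate at C4 and O-silylation of the extended enolate, the standard second stage, gives the diene, and the arylmethyl group turns away from C2 to avoid allylic strain, which sets the Z geometry at C3=C4.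

**Step 8**
Reactants: 13 ethoxyacetylene; 14 butanal
Product: 16 1-ethoxyhex-1-yn-3-ol, via lithium ethoxyacetylide 15 (not isolated)
Conditions: 13, n-BuLi, THF, -78 °C; then 14, -78 to 0 °C; sat. aq NH4Cl
Reagents that add atoms: none
Why: This is a 1,2-addition of a lithium acetylide to an aldehyde, and the racemic carbinol centre is removed in the next step.

**Step 9**
Reactants: 16 1-ethoxyhex-1-yn-3-ol
Product: 17 1-ethoxyhex-1-yn-3-one
Conditions: activated MnO2 (15 equiv), CH2Cl2, rt; filtration through Celite, used at once
Reagents that add atoms: none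
Why: MnO2 oxidation of a propargylic alcohol runs under neutral, non-aqueous conditions and ends with a filtration, which suits an ynol ether that acid would hydrate or divert into a Meyer-Schuster rearrangement, and no amine nucleophile is set free that could add to the ynone.

**Step 10**
Reactants: 12 (3Z)-5-[4,6-bis(benzyloxy)-2-methoxy-3-methylphenyl]-1-methoxy-2-methyl-1,3-bis(trimethylsilyloxy)penta-1,3-diene; 17 1-ethoxyhex-1-yn-3-one
Product: 20 1-{3-[4,6-bis(benzyloxy)-2-methoxy-3-methylbenzyl]-2-ethoxy-4,6-dihydroxy-5-methylphenyl}butan-1-one (ring A complete with OEt at C6; ring B as 2',4'-dibenzyl ether with C3'-H), via cyclohexadiene cycloadduct 18 (not isolated), via bis(trimethylsilyl) ether 19 (not isolated)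
Conditions: 17 (2 equiv), PhMe (1 M), argon, rt to 70 °C; then 0.5 M aq HCl, THF, 0 °C
Reagents that add atoms: none
Why: Proposed new method: the diene terminus C4 (future C5), which carries the largest HOMO coefficient, should bond first to the OEt-bearing alkyne carbon, still the electrophilic beta position of the ynone, and the developing allenolate carbon then closes onto the ketene acetal carbon, so that C5-C6 and C1-C2 form in one concerted but strongly asynchronous (4+2) event or, at the limit, by Mukaiyama-Michael addition followed by Claisen-type collapse of the zwitterion. The closest known reaction type is the Diels-Alder cycloaddition of 1-alkoxy-1,3-bis(silyloxy)dienes with acetylenic ketones and esters to give resorcinols, and what has not been shown is a 1-alkoxyalk-1-yn-3-one as dienophile and a ring that ends up hexasubstituted. Ring A closes as a six-membered carbocycle in an intermolecular (4+2) mode, after which cycloadduct 18 aromatizes by 1,4-loss of methanol (H from C5, OMe from C2) to 19 and dilute acid strips the two silyl groups. No stereocentre is created in the product, since the two sp3 carbons of 18 are flattened on aromatization. Regioselectivity is the only selectivity needed and it rests on matched polarity, because both oxygen donors of the diene push towards C4 while the carbonyl group makes the OEt-bearing carbon the acceptor, and the Z geometry at C3=C4 places the arylmethyl group outside in the s-cis conformer. The temperature is capped at 70 °C because ethyl ynol ethers lose ethylene by a retro-ene path on stronger heating, and the excess of 17 and the high concentration are meant to offset the donor-raised LUMO.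

**Step 11**
Reactants: 20 1-{3-[4,6-bis(benzyloxy)-2-methoxy-3-methylbenzyl]-2-ethoxy-4,6-dihydroxy-5-methylphenyl}butan-1-one
Product: 21 1-[3-(4,6-dihydroxy-2-methoxy-3-methylbenzyl)-2-ethoxy-4,6-dihydroxy-5-methylphenyl]butan-1-one
Conditions: H2 (1 atm), Pd/C (10 wt %), EtOAc-MeOH, rt
Reagents that add atoms: none
Why: Catalytic hydrogenolysis removes aryl benzyl ethers, while the chelated aryl ketone, the alkyl ethers and the diarylmethane C-C bonds are not touched at one atmosphere and room temperature.

**Step 12**
Reactants: 21 1-[3-(4,6-dihydroxy-2-methoxy-3-methylbenzyl)-2-ethoxy-4,6-dihydroxy-5-methylphenyl]butan-1-one; 22 butyryl chloride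
Product: 23 6-O-ethylmargaspidin (margaspidin with OEt in place of OH at C6 of ring A)
Conditions: 22 (1.1 equiv), AlCl3 (6 equiv), CH2Cl2-MeNO2, 0 °C to rt; then ice-cold 1 M aq HCl
Reagents that add atoms: none
Why: Friedel-Crafts C-acylation is the standard entry to acylphloroglucinols, C3' (flanked by two hydroxyl groups and para to the methoxy group) is the only unsubstituted aromatic carbon in 21, and any phenol ester formed on the way should reach the same carbon by Fries rearrangement.

**Step 13**
Reactants: 23 6-O-ethylmargaspidin
Product: 24 margaspidin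
Conditions: BCl3 (6 equiv), CH2Cl2, -78 to 0 °C; then H2O
Reagents that add atoms: none
Why: In this chelation-directed ether cleavage BCl3 binds the ring A ketone oxygen and the neighbouring C6 ethoxy oxygen in a six-membered chelate and chloride removes the ethyl group, whereas the C6' methoxy group lies para to the ring B ketone, cannot chelate and should survive at or below 0 °C.

**Compound list**
1 | 2-methylphloroglucinol | Cc1c(O)cc(O)cc1O | starting material
2 | N,N-dimethyl-(2,4,6-trihydroxy-3-methylbenzylidene)iminium chloride | C[N+](C)=Cc1c(O)cc(O)c(C)c1O.[Cl-] | intermediate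
3 | 2,4,6-trihydroxy-3-methylbenzaldehyde | Cc1c(O)cc(O)c(C=O)c1O | intermediate
4 | 4,6-bis(benzyloxy)-2-hydroxy-3-methylbenzaldehyde | Cc1c(OCc2ccccc2)cc(OCc2ccccc2)c(C=O)c1O | intermediate
5 | 4,6-bis(benzyloxy)-2-methoxy-3-methylbenzaldehyde | Cc1c(OCc2ccccc2)cc(OCc2ccccc2)c(C=O)c1OC | intermediate
6 | methyl 2-methylacetoacetate | COC(=O)C(C)C(C)=O | starting material
7 | dilithio dianion of methyl 2-methylacetoacetate | [Li+].[Li+].COC([O-])=C(C)C([O-])=C | intermediate
8 | methyl 5-[4,6-bis(benzyloxy)-2-methoxy-3-methylphenyl]-5-hydroxy-2-methyl-3-oxopentanoate (diastereomer mixture) | COC(=O)C(C)C(=O)CC(O)c1c(OCc2ccccc2)cc(OCc2ccccc2)c(C)c1OC | intermediate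
9 | methyl 5-[4,6-bis(benzyloxy)-2-methoxy-3-methylphenyl]-2-methyl-3-oxopentanoate (racemic) | COC(=O)C(C)C(=O)CCc1c(OCc2ccccc2)cc(OCc2ccccc2)c(C)c1OC | intermediate
10 | methyl 5-[4,6-bis(benzyloxy)-2-methoxy-3-methylphenyl]-2-methyl-3-(trimethylsilyloxy)pent-2-enoate (E/Z undefined) | COC(=O)C(C)=C(O[Si](C)(C)C)CCc1c(OCc2ccccc2)cc(OCc2ccccc2)c(C)c1OC | intermediate
11 | lithium dienolate of 10 | [Li+].COC([O-])=C(C)/C(O[Si](C)(C)C)=C/Cc1c(OCc2ccccc2)cc(OCc2ccccc2)c(C)c1OC | intermediate
12 | (3Z)-5-[4,6-bis(benzyloxy)-2-methoxy-3-methylphenyl]-1-methoxy-2-methyl-1,3-bis(trimethylsilyloxy)penta-1,3-diene | COC(O[Si](C)(C)C)=C(C)/C(O[Si](C)(C)C)=C/Cc1c(OCc2ccccc2)cc(OCc2ccccc2)c(C)c1OC | intermediate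
13 | ethoxyacetylene | C#COCC | starting material
14 | butanal | CCCC=O | starting material
15 | lithium ethoxyacetylide | [Li+].[C-]#COCC | intermediate
16 | 1-ethoxyhex-1-yn-3-ol (racemic) | CCCC(O)C#COCC | intermediate
17 | 1-ethoxyhex-1-yn-3-one | CCCC(=O)C#COCC | intermediate
18 | 1,4-cyclohexadiene cycloadduct (C2 bears OMe and OSiMe3, C5 bears H and CH2Ar; diastereomer mixture) | CCCC(=O)C1=C(OCC)C(Cc2c(OCc3ccccc3)cc(OCc3ccccc3)c(C)c2OC)C(O[Si](C)(C)C)=C(C)C1(OC)O[Si](C)(C)C | intermediate
19 | 2,4-bis(trimethylsilyl) ether of 20 | CCCC(=O)c1c(O[Si](C)(C)C)c(C)c(O[Si](C)(C)C)c(Cc2c(OCc3ccccc3)cc(OCc3ccccc3)c(C)c2OC)c1OCC | intermediate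
20 | 1-{3-[4,6-bis(benzyloxy)-2-methoxy-3-methylbenzyl]-2-ethoxy-4,6-dihydroxy-5-methylphenyl}butan-1-one | CCCC(=O)c1c(O)c(C)c(O)c(Cc2c(OCc3ccccc3)cc(OCc3ccccc3)c(C)c2OC)c1OCC | intermediate
21 | 1-[3-(4,6-dihydroxy-2-methoxy-3-methylbenzyl)-2-ethoxy-4,6-dihydroxy-5-methylphenyl]butan-1-one | CCCC(=O)c1c(O)c(C)c(O)c(Cc2c(O)cc(O)c(C)c2OC)c1OCC | intermediate
22 | butyryl chloride | CCCC(=O)Cl | starting material
23 | 6-O-ethylmargaspidin | CCCC(=O)c1c(O)c(C)c(O)c(Cc2c(O)c(C(=O)CCC)c(O)c(C)c2OC)c1OCC | intermediate
24 | margaspidin | CCCC(=O)c1c(O)c(C)c(O)c(Cc2c(O)c(C(=O)CCC)c(O)c(C)c2OC)c1O | target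

**Step count**
Total step count: 13. Longest linear sequence: 11 (steps 1-7 and 10-13). The ynone branch has 2 steps (8 and 9).

**Steps most likely to fail**

Step 10. Several processes could defeat the cycloaddition.
- It may be too slow, because the ethoxy donor raises the alkyne LUMO and both partners are crowded.
- Over the long reaction time the ynol ether may fragment by retro-ene loss of ethylene.
- Silyl transfer may halt the sequence at the open-chain Michael stage.
- Adventitious moisture may hydrolyse the diene.

The fallback gives up the de novo construction of ring A and uses the classical methylene coupling of two preformed acylphloroglucinols. It sets out from 1 and 22. Friedel-Crafts acylation (AlCl3, CH2Cl2-MeNO2) gives 2,4,6-trihydroxy-3-methylbutyrophenone F1. One portion is mono-O-methylated at its unchelated para hydroxyl (Me2SO4, 1 equiv, K2CO3, acetone) to aspidinol F2. The other portion undergoes Mannich aminomethylation at its only free ring carbon (aq CH2O, Me2NH, EtOH) to give 3-[(dimethylamino)methyl]-2,4,6-trihydroxy-5-methylbutyrophenone F3. Heating F3 with F2 in dioxane releases the ortho-quinone methide of ring A, which the single free carbon of F2 captures. The sequence returns to the route at 24.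

Step 12. Ring B is very electron-rich before it is acylated, so ipso protonation or ipso acylation at C1' may trigger retro-Friedel-Crafts scission and scrambling of the methylene bridge. Persistent O-acylation and loss of the hindered methyl ether are further hazards. Premature loss of the ethyl group would be harmless.

The fallback avoids strong acid by building the acyl group in three mild stages on the benzyl-protected stage, and it sets out from 20. Vilsmeier-Haack formylation (POCl3, DMF, then H2O) at the only free ring carbon gives the 3'-carbaldehyde F4. Excess n-PrMgCl (THF, -78 to 0 °C) first deprotonates the two ring A phenols, which shields the chelated ketone, and then adds to the aldehyde to give the 3'-(1-hydroxybutyl) compound F5. MnO2 in CH2Cl2 oxidises this activated benzylic alcohol to the 3'-butyryl dibenzyl ether F6. Hydrogenolysis (H2, Pd/C) then bypasses 21 and returns to the route at 23.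

Step 5. Elimination to the conjugated enone may outrun hydride capture. The benzylic cation may instead be intercepted by the free ring carbon of a second molecule (oligomerisation) or by the ester carbonyl (lactonisation), and the acid may start to remove benzyl groups.

The fallback makes the elimination deliberate and reduces the alkene without any cation, and it sets out from 8. A catalytic amount of TsOH in dilute PhMe at rt dehydrates it to methyl (E)-5-[4,6-bis(benzyloxy)-2-methoxy-3-methylphenyl]-2-methyl-3-oxopent-4-enoate F7. Hydrogenation over Pd/C poisoned with Ph2S (EtOAc, rt) saturates the olefin while leaving the aryl benzyl ethers alone, and the sequence returns to the route at 9.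

**Further compounds**
F1 | step 10 | 2,4,6-trihydroxy-3-methylbutyrophenone | CCCC(=O)c1c(O)cc(O)c(C)c1O
F2 | step 10 | aspidinol (2,6-dihydroxy-4-methoxy-3-methylbutyrophenone) | CCCC(=O)c1c(O)cc(OC)c(C)c1O
F3 | step 10 | 3-[(dimethylamino)methyl]-2,4,6-trihydroxy-5-methylbutyrophenone | CCCC(=O)c1c(O)c(CN(C)C)c(O)c(C)c1O
F4 | step 12 | 3'-carbaldehyde of 20 | CCCC(=O)c1c(O)c(C)c(O)c(Cc2c(OCc3ccccc3)c(C=O)c(OCc3ccccc3)c(C)c2OC)c1OCC
F5 | step 12 | 3'-(1-hydroxybutyl) derivative of 20 (racemic) | CCCC(=O)c1c(O)c(C)c(O)c(Cc2c(OCc3ccccc3)c(C(O)CCC)c(OCc3ccccc3)c(C)c2OC)c1OCC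
F6 | step 12 | 3'-butyryl derivative of 20 (2',4'-di-O-benzyl-6-O-ethylmargaspidin) | CCCC(=O)c1c(O)c(C)c(O)c(Cc2c(OCc3ccccc3)c(C(=O)CCC)c(OCc3ccccc3)c(C)c2OC)c1OCC
F7 | step 5 | methyl (E)-5-[4,6-bis(benzyloxy)-2-methoxy-3-methylphenyl]-2-methyl-3-oxopent-4-enoate | COC(=O)C(C)C(=O)/C=C/c1c(OCc2ccccc2)cc(OCc2ccccc2)c(C)c1OC
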